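Which flask ends with more target, larch or elm, and how much does each hold at its end?

| flask | substrate | temperature | remark | time |
|---|---|---|---|---|
| Tuesday's | 0.40 M | −45 °C | run made earlier |  |
| Wednesday's | 1.6 M | −30 °C | run made earlier |  |
| larch | 0.80 M |  | at −20 °C until 3.0 min, from then on at −40 °C | 15 min |
| elm | 0.80 M |  | at −20 °C throughout | 10 min |

| run | time / min | target / % |
|---|---|---|
| Tuesday's | 15.0 | 6.6 |
| Tuesday's | 30.0 | 11.7 |
| Tuesday's | 50.0 | 17.9 |
| Tuesday's | 60.0 | 20.3 |
| Wednesday's | 8.00 | 33.3 |
| Wednesday's | 15.0 | 48.7 |
| Wednesday's | 25.0 | 58.8 |
| Wednesday's | 30.0 | 60.6 |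

(each reading ± 0.3 percentage points)
1. which one finishes higher in amount of target, in percent of the substrate charged ("neither" within 2 percentage points) (larch / elm / neither)
2. amount of target at the end, in percent of the substrate charged, larch
3. amount of target at the end, in percent of the substrate charged, elm
- in a conversion other conformer counts as not yet reacted

What do you read from Wednesday's run? Suppose substrate falls first-order and target takes a fixed fraction of what falls. Then the readings at 15.0 min and 30.0 min, one time double the other, give a loss constant of 0.0939 min⁻¹ and a plateau of 64.4% of the charge. Tuesday's readings at 30.0 min and 60.0 min give 0.0103 min⁻¹ and 44.2% in the same way.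

How firm is Tuesday's plateau? Not very: it rests on a difference of 3.1 percentage points between readings that each scatter by 0.3 points. I carry it with that doubt.

What do you carry to −20 °C? Each plateau is a share, so as odds of target against the rest they read 0.791 and 1.81. The two runs differ in charge as well as in temperature; I assume the charge has no effect, and I let these odds and the loss constant each change by a steady factor per degree. The odds then reach 3.15, which gives a target share of 75.9%: the fraction of the charge consumed that ends as target, a selectivity. The loss constant becomes 0.411 min⁻¹.

Is that share your answer for elm? It is the first round, which treats the charge as consumed. On the second round I put the loss back in: after 10 min, I reckon that elm keeps 1.64% of its substrate, so my estimate of its target is 74.7%.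

And larch? By 3.0 min I reckon that larch holds 53.8% target, with 29.1% substrate left. At −40 °C my estimate of the loss constant is 0.0215 min⁻¹ and of the share 51.0%. The remaining 12.0 min add 3.38% on this reckoning, so my estimate for larch is 57.2%, less than my estimate for elm.

The forecast also names elm, but with slightly different figures from mine: 55% for larch and 74% for elm. Its ground is “Warmer therefore favours target.”

The flasks give elm as the higher: larch 52.8%, elm 68.3%.

    other conformer → isomer of the product (k = 2.40 min⁻¹, Ea = 58.0 kJ mol⁻¹)
    target ⇌ isomer of the product (K = 2.04, k = 0.00990 min⁻¹, Ea = 83.0 kJ mol⁻¹, ΔH = −54.0 kJ mol⁻¹)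
    substrate → target (k = 0.276 min⁻¹, Ea = 80.0 kJ mol⁻¹)
    substrate ⇌ other conformer (K = 0.610, k = 0.101 min⁻¹, Ea = 69.0 kJ mol⁻¹, ΔH = −36.0 kJ mol⁻¹)
    (constants at −20 °C)

With the path from target to isomer of the product struck out, both ways, elm ends at 72.6%. The target share times elm's conversion of 97.4% gives 73.9%. Elm read at 4.0 min, with 22.7% substrate and 1.05% other conformer remaining, gets 57.9% from the same share and holds 56.3% target.

The readings come from a simulation on assumed constants; the scatter is artificial.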